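**Retrosynthetic overview**

1. Numbering: carbocycle C1 (ring carbon bearing =CH2), C2–C4, C5 (CMe2), C6 and C10 (ring fusion), C7, C8, C9 (quaternary); side unit C11 (CH on C9), C12 (acetal CH), O13, C14 (lactone C=O), C15 (CHOAc), C16 (bridgehead CH), C17 (CH–CO2Me), O18, C19 (ester carbon). The strategy rests on C1 and C4 lying 1,4 across the seven-membered ring (C1–C2–C3–C4–C5–C6–C10), next to C10 and C5: the footprint of a cyclobutane built on a cyclopentane-1,3-dione enol (C10=C4) and then cut at C10–C4.
2. Side unit: C15–OAc from oxidation of the lactone enolate; lactone bridge C12–O13 by transacetalisation; tetrahydrofuran ring by radical closure C11–C16 of an iodoacetal made from the C11=C12 enol ether and an (R)-hydroxy enoate that carries C17; the enol ether from the C9–CH2O arm.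
3. Carbocycle: C1 methylidene by Wittig reaction and C4 deoxygenation trace back to the 1,4-diketone; this comes from [2+2] photocycloaddition of the dione enol C10=C4 to the tethered C6=C5 alkene (bonds C10–C6 and C4–C5) and retro-aldol cleavage of C10–C4.
4. Photosubstrate: cyclobutene bis-silyl enol ether aldol/ring expansion on an α-quaternary aldehyde; C9 from enzymatic desymmetrisation of a dialkylated methylmalonate.
5. Ring order: cyclopentane (C6–C10) and cyclobutane together, seven-membered ring by ring expansion, tetrahydrofuran, then the δ-lactone bridge.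

Key step: step 8

Assumption: pig liver esterase is taken to give the (R)-half-ester, the sense recalled for 2-alkyl-2-methylmalonates with longer alkyl chains (with the opposite sense the order of reducing acid and ester is exchanged), and methyl (R)-2-hydroxybut-3-enoate is taken as a purchasable single enantiomer.

**Route**

Step 1
Reactants: 1 dimethyl 2-methylmalonate; 2 5-bromo-2-methylpent-2-ene
Product: 3 dimethyl 2-methyl-2-(4-methylpent-3-en-1-yl)malonate
Conditions: NaH, THF–DMF, 0 → 60 °C
Reagents that add atoms: none
Why: Malonate alkylation (SN2 of the sodium enolate on a primary bromide) makes the prochiral quaternary carbon that becomes C9.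

Step 2
Reactants: 3 dimethyl 2-methyl-2-(4-methylpent-3-en-1-yl)malonate
Product: 4 (R)-2-(methoxycarbonyl)-2,6-dimethylhept-5-enoic acid
Conditions: pig liver esterase, phosphate buffer pH 7.5, DMSO (10%), 25 °C; acidify
Reagents that add atoms: water, O
Why: Enzymatic desymmetrisation: the esterase hydrolyses one of the two enantiotopic methyl esters of the 2,2-dialkylmalonate, which sets C9 (sense as assumed above).

Step 3
Reactants: 4 (R)-2-(methoxycarbonyl)-2,6-dimethylhept-5-enoic acid
Product: 5 (S)-2-(hydroxymethyl)-2,6-dimethylhept-5-enoic acid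
Conditions: LiBH4, THF, 0 → 65 °C; aq. HCl work-up
Reagents that add atoms: none
Why: Chemoselective borohydride reduction: LiBH4 reduces the methyl ester while the lithium carboxylate is inert, so the ester arm becomes the hydroxymethyl group (future C11) and C9 is untouched.

Step 4
Reactants: 5 (S)-2-(hydroxymethyl)-2,6-dimethylhept-5-enoic acid
Product: 7 (S)-2,6-dimethyl-2-[(triisopropylsilyloxy)methyl]hept-5-enoic acid, via triisopropylsilyl ester 6 (not isolated)
Conditions: iPr3SiCl, imidazole, DMF, 20 °C; then AcOH–THF–H2O, 20 °C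
Reagents that add atoms: triisopropylsilyl chloride, CC(C)[Si](Cl)(C(C)C)C(C)C
Why: Silylation of the neopentyl alcohol; the silyl ester formed at the same time is far more labile than the silyl ether and is removed by mild aqueous acid.

Step 5
Reactants: 7 (S)-2,6-dimethyl-2-[(triisopropylsilyloxy)methyl]hept-5-enoic acid
Product: 8 (R)-2,6-dimethyl-2-[(triisopropylsilyloxy)methyl]hept-5-en-1-ol
Conditions: LiAlH4, THF, 0 → 40 °C; Rochelle salt, 0 °C
Reagents that add atoms: none
Why: Hydride reduction of the carboxylic acid to the primary alcohol; the bulky silyl group and a cold, neutral work-up guard against 1,3-silyl migration between the two CH2O arms, which would racemise C9.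

Step 6
Reactants: 8 (R)-2,6-dimethyl-2-[(triisopropylsilyloxy)methyl]hept-5-en-1-ol
Product: 9 (S)-2,6-dimethyl-2-[(triisopropylsilyloxy)methyl]hept-5-enal
Conditions: Dess–Martin periodinane, NaHCO3, CH2Cl2, 20 °C
Reagents that add atoms: none
Why: Dess–Martin oxidation of a neopentyl alcohol to an aldehyde that has no α-hydrogen and cannot epimerise.

Step 7
Reactants: 9 (S)-2,6-dimethyl-2-[(triisopropylsilyloxy)methyl]hept-5-enal; 10 1,2-bis(trimethylsilyloxy)cyclobutene
Product: 12 3-hydroxy-2-[(R)-2,6-dimethyl-1-(triisopropylsilyloxy)hept-5-en-2-yl]cyclopent-2-en-1-one (dione enol), via cyclobutanone aldol adduct 11 (not isolated)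
Conditions: BF3·OEt2, CH2Cl2, −78 °C; then CF3CO2H, 0 → 20 °C
Reagents that add atoms: none
Why: Mukaiyama-type aldol of the bis-silyl enol ether with the aldehyde, followed by acid-induced semipinacol ring expansion of the 2-silyloxycyclobutanone (acyl shift), gives the 2-substituted cyclopentane-1,3-dione, the aldehyde carbon becoming C10.

Step 8
Reactants: 12 3-hydroxy-2-[(R)-2,6-dimethyl-1-(triisopropylsilyloxy)hept-5-en-2-yl]cyclopent-2-en-1-one
Product: 14 cis-fused hydroazulene-1,4-dione carrying 5,5-dimethyl and 9-methyl-9-(triisopropylsilyloxymethyl) groups, via cyclobutanol photoadduct 13 (not isolated)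
Conditions: hν (medium-pressure Hg lamp, Pyrex), MeCN, 20 °C; then DBU (cat.), CH2Cl2, 20 °C
Reagents that add atoms: none
Why: De Mayo reaction: the excited enone of the enolised dione (C1=O, C10=C4) adds to the tethered C6=C5 alkene, first joining C10 to C6 and then, by collapse of the 1,4-diradical, C4 to C5; the resulting cyclobutanol 13 is a strained β-hydroxy ketone and opens by retro-aldol cleavage of C10–C4, which enlarges the dione ring by two carbons to the seven-membered 1,4-diketone. The closest known reaction type is the intramolecular de Mayo reaction of alkenyl 1,3-diketone enols (enol–alkene [2+2] photocycloaddition followed by retro-aldol ring expansion). The cyclopentane closes by 5-exo attack of C10 on C6 (three-atom tether C9–C8–C7), the cyclobutane by diradical recombination, and the seven-membered ring arises by fragmentation and not by a direct closure. C6 is set relative to C9 in the first bond formation, where the chain should fold with the bulkier silyloxymethyl arm turned away from the developing cyclobutane so that the C6–C5 bond lies on the C9-methyl face; C10 is set afterwards by protonation of the retro-aldol enolate and base equilibration of this α-keto centre to the more stable cis ring fusion. The step needs straight and not crossed regiochemistry, which the three-atom tether secures, and facial selectivity at C6, which rests on the size difference between methyl and CH2OSi(iPr)3 at C9.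

Step 9
Reactants: 14 cis-fused hydroazulene-1,4-dione
Product: 15 1-methylidene-hydroazulen-4-one (C4 ketone kept; other groups unchanged)
Conditions: Ph3PCH3Br, KOtBu, toluene, 0 → 20 °C
Reagents that add atoms: methyltriphenylphosphonium bromide, C[P+](c1ccccc1)(c1ccccc1)c1ccccc1.[Br-]
Why: Wittig methylenation should take the C1 ketone (its α-carbon C10 is a CH) in preference to the C4 ketone shielded by quaternary C5, and any epimerisation at C10 before olefination returns the cis fusion.

Step 10
Reactants: 15 1-methylidene-hydroazulen-4-one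
Product: 16 1-methylidene-hydroazulen-4-ol (mixture of C4 epimers)
Conditions: LiAlH4, Et2O, 0 °C
Reagents that add atoms: none
Why: Hydride reduction of the hindered C4 ketone; the configuration of the new carbinol is lost in step 12.

Step 11
Reactants: 16 1-methylidene-hydroazulen-4-ol
Product: 18 O-(C4-alkyl) S-methyl dithiocarbonate (xanthate), via sodium xanthate 17 (not isolated)
Conditions: NaH, imidazole (cat.), THF, 0 → 40 °C; CS2; then MeI
Reagents that add atoms: carbon disulfide, S=C=S; iodomethane, CI
Why: Xanthate formation (alkoxide, CS2, then S-methylation) prepares the secondary alcohol for radical deoxygenation.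

Step 12
Reactants: 18 O-(C4-alkyl) S-methyl dithiocarbonate
Product: 19 cis-fused 1-methylidene-5,5,9-trimethyl-9-(triisopropylsilyloxymethyl)hydroazulene
Conditions: Bu3SnH, AIBN (cat.), toluene, 110 °C
Reagents that add atoms: none
Why: Barton–McCombie deoxygenation: the secondary C4 radical is reduced by the stannane faster than it could add to the C1 methylidene group, for which only 4-exo or 5-endo modes are open.

Step 13
Reactants: 19 silyl ether
Product: 20 [(1R,3aR,8aS)-1,4,4-trimethyl-8-methylidenedecahydroazulen-1-yl]methanol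
Conditions: Bu4NF, THF, 20 → 50 °C
Reagents that add atoms: none
Why: Fluoride cleavage of the silyl ether frees the neopentyl alcohol at C11.

Step 14
Reactants: 20 [(1R,3aR,8aS)-1,4,4-trimethyl-8-methylidenedecahydroazulen-1-yl]methanol
Product: 21 (1R,3aR,8aS)-1,4,4-trimethyl-8-methylidenedecahydroazulene-1-carbaldehyde
Conditions: Dess–Martin periodinane, NaHCO3, CH2Cl2, 20 °C
Reagents that add atoms: none
Why: Dess–Martin oxidation gives the non-enolisable C11 aldehyde beside quaternary C9.

Step 15
Reactants: 21 (1R,3aR,8aS)-1,4,4-trimethyl-8-methylidenedecahydroazulene-1-carbaldehyde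
Product: 22 methyl enol ether (C11=C12–OMe on C9; E/Z mixture)
Conditions: MeOCH2PPh3Cl, KN(SiMe3)2, THF, 0 → 20 °C
Reagents that add atoms: (methoxymethyl)triphenylphosphonium chloride, COC[P+](c1ccccc1)(c1ccccc1)c1ccccc1.[Cl-]
Why: Wittig reaction with the methoxymethylene ylide adds C12 as an enol ether, whose alkene geometry is of no consequence.

Step 16
Reactants: 23 methyl (R)-2-hydroxybut-3-enoate; 24 tert-butyl acrylate
Product: 25 1-tert-butyl 5-methyl (R,E)-4-hydroxypent-2-enedioate
Conditions: second-generation Hoveyda–Grubbs catalyst RuCl2(H2IMes)(=CH-C6H4-2-OiPr) (cat.), CH2Cl2, 40 °C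
Reagents that add atoms: none
Why: Olefin cross-metathesis of an allylic alcohol with an acrylate gives the E-enoate; the carbinol stereocentre (future C17) comes from the starting material and is not touched.

Step 17
Reactants: 22 methyl enol ether; 25 1-tert-butyl 5-methyl (R,E)-4-hydroxypent-2-enedioate
Product: 26 mixed iodoacetal (C11–I; C12 bearing OMe and O18–C17; mixture at C11 and C12)
Conditions: N-iodosuccinimide, 4 Å MS, CH2Cl2, −40 → 0 °C
Reagents that add atoms: N-iodosuccinimide, O=C1CCC(=O)N1I
Why: Iodoacetalisation (first half of the Ueno–Stork sequence): iodonium attack on the electron-rich enol ether at C11 and capture of the oxocarbenium ion at C12 by alcohol 25, the 1,1-disubstituted C1 alkene being far less nucleophilic.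

Step 18
Reactants: 26 mixed iodoacetal
Product: 27 2-methoxytetrahydrofuran (C12 anomers; C9 group on C11 cis to the C16 CH2CO2tBu arm; arm trans to the C17 methyl ester)
Conditions: Bu3SnH, Et3B (cat.), air, toluene, −78 → 0 °C
Reagents that add atoms: none
Why: Ueno–Stork 5-exo-trig radical cyclisation of the C11 radical onto the β-carbon (C16) of the enoate; a chair-like transition state with the C17 ester and the C9 group on the radical carbon both pseudo-equatorial should give the C16 side chain trans to the ester and cis to the C9 group, the latter being the less secure preference.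

Step 19
Reactants: 27 2-methoxytetrahydrofuran
Product: 29 2,7-dioxabicyclo[3.2.1]octan-3-one (lactone acetal; C15 still CH2; C9 group on C11 syn to the lactone bridge; C17 ester exo), via trimethylsilyl ester 28 (not isolated)
Conditions: Me3SiOTf, 2,6-lutidine, CH2Cl2, −20 → 0 °C
Reagents that add atoms: none
Why: Lewis-acid-mediated transacetalisation: the tert-butyl ester is cleaved to the silyl ester, the methyl acetal ionises to the C12 oxocarbenium ion, and the carboxyl on the C16 side chain can add only on its own face, so the lactone bridge fixes C12 (acyl acetal formation).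

Step 20
Reactants: 29 2,7-dioxabicyclo[3.2.1]octan-3-one
Product: 30 C15-hydroxy lactone acetal (hydroxyl equatorial and anti to the C11 bridge)
Conditions: KN(SiMe3)2, THF, −78 °C; 2-(phenylsulfonyl)-3-phenyloxaziridine, −78 °C; AcOH
Reagents that add atoms: 2-(phenylsulfonyl)-3-phenyloxaziridine, O=S(=O)(c1ccccc1)N1OC1c1ccccc1
Why: Davis oxidation of the lactone enolate (the lactone α-CH2 is more acidic than the hindered α-alkoxy ester C–H): the C9 group on the one-carbon bridge lies over the lactone ring, so oxygen is delivered to the opposite face, which gives the equatorial and also more stable C15 alcohol.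

Step 21
Reactants: 30 C15-hydroxy lactone acetal
Product: 31 target, methyl (1S,4S,5R,6R,8R)-4-acetoxy-3-oxo-8-[(1R,3aR,8aS)-1,4,4-trimethyl-8-methylidenedecahydroazulen-1-yl]-2,7-dioxabicyclo[3.2.1]octane-6-carboxylate
Conditions: Ac2O, pyridine, DMAP (cat.), CH2Cl2, 0 → 20 °C
Reagents that add atoms: acetic anhydride, CC(=O)OC(C)=O
Why: DMAP-catalysed acetylation of the secondary alcohol; the α-acetoxy lactone formed is already the more stable C15 epimer.

**Compound list**

1 | dimethyl 2-methylmalonate | COC(=O)C(C)C(=O)OC | starting material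
2 | 5-bromo-2-methylpent-2-ene | CC(C)=CCCBr | starting material
3 | dimethyl 2-methyl-2-(4-methylpent-3-en-1-yl)malonate | COC(=O)C(C)(CCC=C(C)C)C(=O)OC | intermediate
4 | (R)-2-(methoxycarbonyl)-2,6-dimethylhept-5-enoic acid | OC(=O)[C@](C)(C(=O)OC)CCC=C(C)C | intermediate
5 | (S)-2-(hydroxymethyl)-2,6-dimethylhept-5-enoic acid | OC(=O)[C@](C)(CO)CCC=C(C)C | intermediate
6 | triisopropylsilyl (S)-2,6-dimethyl-2-[(triisopropylsilyloxy)methyl]hept-5-enoate (not isolated) | CC(C)[Si](C(C)C)(C(C)C)OC(=O)[C@](C)(CO[Si](C(C)C)(C(C)C)C(C)C)CCC=C(C)C | intermediate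
7 | (S)-2,6-dimethyl-2-[(triisopropylsilyloxy)methyl]hept-5-enoic acid | OC(=O)[C@](C)(CO[Si](C(C)C)(C(C)C)C(C)C)CCC=C(C)C | intermediate
8 | (R)-2,6-dimethyl-2-[(triisopropylsilyloxy)methyl]hept-5-en-1-ol | OC[C@](C)(CO[Si](C(C)C)(C(C)C)C(C)C)CCC=C(C)C | intermediate
9 | (S)-2,6-dimethyl-2-[(triisopropylsilyloxy)methyl]hept-5-enal | O=C[C@](C)(CO[Si](C(C)C)(C(C)C)C(C)C)CCC=C(C)C | intermediate
10 | 1,2-bis(trimethylsilyloxy)cyclobutene | C[Si](C)(C)OC1=C(O[Si](C)(C)C)CC1 | starting material
11 | 2-[1-hydroxy-(2S)-2,6-dimethyl-2-[(triisopropylsilyloxy)methyl]hept-5-enyl]-2-(trimethylsilyloxy)cyclobutanone (mixture at the two new centres; not isolated) | O=C1CCC1(O[Si](C)(C)C)C(O)[C@](C)(CO[Si](C(C)C)(C(C)C)C(C)C)CCC=C(C)C | intermediate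
12 | 3-hydroxy-2-[(R)-2,6-dimethyl-1-(triisopropylsilyloxy)hept-5-en-2-yl]cyclopent-2-en-1-one (dione enol; key-step precursor) | O=C1CCC(O)=C1[C@](C)(CO[Si](C(C)C)(C(C)C)C(C)C)CCC=C(C)C | intermediate
13 | tricyclic cyclobutanol photoadduct (bonds C10–C6 and C4–C5; hydroxyl on C4; cyclobutane on the C9-methyl face; not isolated) | O=C1CC[C@@]2(O)C(C)(C)[C@@H]3CC[C@@](C)(CO[Si](C(C)C)(C(C)C)C(C)C)[C@]123 | intermediate
14 | cis-fused hydroazulene-1,4-dione, 5,5,9-trimethyl-9-(triisopropylsilyloxymethyl); H6, H10 and the CH2OSi arm on one face, C9 methyl on the other (key-step product) | O=C1CCC(=O)C(C)(C)[C@@H]2CC[C@@](C)(CO[Si](C(C)C)(C(C)C)C(C)C)[C@H]12 | intermediate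
15 | 1-methylidene analogue of 14 with the C4 ketone kept | C=C1CCC(=O)C(C)(C)[C@@H]2CC[C@@](C)(CO[Si](C(C)C)(C(C)C)C(C)C)[C@H]12 | intermediate
16 | C4 alcohol from 15 (C4 epimer mixture) | C=C1CCC(O)C(C)(C)[C@@H]2CC[C@@](C)(CO[Si](C(C)C)(C(C)C)C(C)C)[C@H]12 | intermediate
17 | sodium O-alkyl dithiocarbonate of 16 (not isolated) | C=C1CCC(OC(=S)[S-])C(C)(C)[C@@H]2CC[C@@](C)(CO[Si](C(C)C)(C(C)C)C(C)C)[C@H]12.[Na+] | intermediate
18 | O-alkyl S-methyl dithiocarbonate of 16 | C=C1CCC(OC(=S)SC)C(C)(C)[C@@H]2CC[C@@](C)(CO[Si](C(C)C)(C(C)C)C(C)C)[C@H]12 | intermediate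
19 | cis-fused 1-methylidene-5,5,9-trimethyl-9-(triisopropylsilyloxymethyl)hydroazulene | C=C1CCCC(C)(C)[C@@H]2CC[C@@](C)(CO[Si](C(C)C)(C(C)C)C(C)C)[C@H]12 | intermediate
20 | [(1R,3aR,8aS)-1,4,4-trimethyl-8-methylidenedecahydroazulen-1-yl]methanol | C=C1CCCC(C)(C)[C@@H]2CC[C@@](C)(CO)[C@H]12 | intermediate
21 | (1R,3aR,8aS)-1,4,4-trimethyl-8-methylidenedecahydroazulene-1-carbaldehyde | C=C1CCCC(C)(C)[C@@H]2CC[C@@](C)(C=O)[C@H]12 | intermediate
22 | methyl enol ether, 1-(2-methoxyethenyl) analogue of 21 (E/Z mixture) | C=C1CCCC(C)(C)[C@@H]2CC[C@@](C)(C=COC)[C@H]12 | intermediate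
23 | methyl (R)-2-hydroxybut-3-enoate | C=C[C@@H](O)C(=O)OC | starting material
24 | tert-butyl acrylate | C=CC(=O)OC(C)(C)C | starting material
25 | 1-tert-butyl 5-methyl (R,E)-4-hydroxypent-2-enedioate | CC(C)(C)OC(=O)/C=C/[C@@H](O)C(=O)OC | intermediate
26 | mixed iodoacetal from 22 and 25 (iodine on C11; OMe and O18–C17 on C12; mixture at C11 and C12; C17 R) | C=C1CCCC(C)(C)[C@@H]2CC[C@@](C)(C(I)C(OC)O[C@H](/C=C/C(=O)OC(C)(C)C)C(=O)OC)[C@H]12 | intermediate
27 | 2-methoxytetrahydrofuran (ring C12, C11, C16, C17, O18; C9 group cis to the CH2CO2tBu arm, arm trans to the C17 ester; both anomers) | C=C1CCCC(C)(C)[C@@H]2CC[C@@](C)([C@@H]3C(OC)O[C@@H](C(=O)OC)[C@@H]3CC(=O)OC(C)(C)C)[C@H]12 | intermediate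
28 | trimethylsilyl ester corresponding to 27 (not isolated) | C=C1CCCC(C)(C)[C@@H]2CC[C@@](C)([C@@H]3C(OC)O[C@@H](C(=O)OC)[C@@H]3CC(=O)O[Si](C)(C)C)[C@H]12 | intermediate
29 | methyl 3-oxo-8-(hydroazulenyl)-2,7-dioxabicyclo[3.2.1]octane-6-carboxylate (C15 is CH2; C9 group syn to the lactone bridge; ester exo) | C=C1CCCC(C)(C)[C@@H]2CC[C@@](C)([C@@H]3[C@@H]4OC(=O)C[C@H]3[C@H](C(=O)OC)O4)[C@H]12 | intermediate
30 | 4-hydroxy derivative of 29 (hydroxyl on C15, anti to the C11 bridge) | C=C1CCCC(C)(C)[C@@H]2CC[C@@](C)([C@@H]3[C@@H]4OC(=O)[C@@H](O)[C@H]3[C@H](C(=O)OC)O4)[C@H]12 | intermediate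
31 | methyl (1S,4S,5R,6R,8R)-4-acetoxy-3-oxo-8-[(1R,3aR,8aS)-1,4,4-trimethyl-8-methylidenedecahydroazulen-1-yl]-2,7-dioxabicyclo[3.2.1]octane-6-carboxylate (configuration as in the SMILES) | C=C1CCCC(C)(C)[C@@H]2CC[C@@](C)([C@@H]3[C@@H]4OC(=O)[C@@H](OC(C)=O)[C@H]3[C@H](C(=O)OC)O4)[C@H]12 | target

**Step count**

Total: 21 steps. Longest linear sequence: 20 steps (steps 1–15 and 17–21); step 16 is a one-step branch.

**Steps most likely to fail**

Step 18 (radical cyclisation). The closure may go with the bulky C9 group trans to the new C16 side chain, which is the sterically easier arrangement, and the two acetal epimers of 26 may differ in their preference; either would give the wrong sense at C11. The fallback sets out from 26 and comes back at 27. The iodoacetal is cyclised as before and the product is accepted as the C11-epimeric tetrahydrofuran F1. Methanol is then removed with Me3SiOTf and iPr2NEt in CH2Cl2 at −20 °C to give the 2,3-dihydrofuran F2, in which C11 is trigonal. Methanol is added back under kinetic control (pyridinium p-toluenesulfonate, MeOH, −20 °C): C11 should be protonated from the face opposite the adjacent C16 side chain, so the C9 group ends cis to it. The selectivity of this protonation would itself have to be tested.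

Step 20 (enolate hydroxylation). The enolate of the acyl acetal may fragment (loss of the C12 alkoxide to a ketene), or the base may also deprotonate C17 next to the methyl ester. The fallback sets out from 29 and comes back at 31. The enolate is trapped as it forms (KN(SiMe3)2 with Me3SiCl present, THF, −78 °C) as the trimethylsilyl ketene acetal F3. This is oxidised with lead tetraacetate, Pb(OAc)4, in CH2Cl2 at −20 °C (Rubottom-type acetoxylation), which should deliver the acetate to the same open face and give the target directly.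

Step 8 (photocycloaddition and ring expansion). Facial selectivity in the first C10–C6 bond formation may be poor, and the free 1,4-diketone may be consumed by secondary photoreactions while irradiation continues. The fallback sets out from 12 and comes back at 14. The enol is acetylated (Ac2O, pyridine) to the enol acetate F4, which is irradiated under the same conditions to the cyclobutyl acetate photoadduct F5; this is photostable and its facial isomers can be separated. K2CO3 in MeOH then removes the acetate, which triggers the retro-aldol cleavage and equilibrates C10 to the cis-fused diketone.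

Further compounds
F1 | step 18 | C11 epimer of tetrahydrofuran 27 | C=C1CCCC(C)(C)[C@@H]2CC[C@@](C)([C@H]3C(OC)O[C@@H](C(=O)OC)[C@@H]3CC(=O)OC(C)(C)C)[C@H]12
F2 | step 18 | 2,3-dihydrofuran with the C11=C12 enol ether double bond | C=C1CCCC(C)(C)[C@@H]2CC[C@@](C)(C3=CO[C@@H](C(=O)OC)[C@@H]3CC(=O)OC(C)(C)C)[C@H]12
F3 | step 20 | trimethylsilyl ketene acetal of lactone 29 | C=C1CCCC(C)(C)[C@@H]2CC[C@@](C)([C@@H]3[C@@H]4OC(O[Si](C)(C)C)=C[C@H]3[C@H](C(=O)OC)O4)[C@H]12
F4 | step 8 | enol acetate of dione 12 | CC(=O)OC1=C([C@](C)(CO[Si](C(C)C)(C(C)C)C(C)C)CCC=C(C)C)C(=O)CC1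
F5 | step 8 | cyclobutyl acetate photoadduct | O=C1CC[C@@]2(OC(C)=O)C(C)(C)[C@@H]3CC[C@@](C)(CO[Si](C(C)C)(C(C)C)C(C)C)[C@]123
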